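The unit I count in is the percentage point of both substrates together charged, and in that unit every reading of the earlier runs carries a scatter of 0.5 percentage points.

| flask | left-handed substrate | right-handed substrate | solid reagent | catalyst | added ligand | temperature | remark | time |
|---|---|---|---|---|---|---|---|---|
| east | 20 mM | 20 mM | 32.8 mM | 82 µM | 68 µM | −5 °C | run made earlier |  |
| south-east | 82 mM | 82 mM | 32.8 mM | 82 µM | 68 µM | 25 °C | run made earlier |  |
| winter | 41 mM | 41 mM | 32.8 mM | 82 µM | 68 µM |  | at 50 °C until 20 min, from then on at 0 °C | 25 min |
| noon | 41 mM | 41 mM | 32.8 mM | 82 µM | 68 µM | 25 °C |  | 25 min |
| spring | 41 mM | 41 mM | 32.8 mM | 82 µM | 68 µM | 0 °C |  | 25 min |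
| dusk | 41 mM | 41 mM | 32.8 mM | 82 µM | 68 µM | 50 °C |  | 25 min |

| run | time / min | left-handed product / % | right-handed product / % |
|---|---|---|---|
| east | 4.00 | 0.6 | 0.5 |
| east | 12.0 | 2.5 | 0.2 |
| east | 20.0 | 5.1 | 0.9 |
| east | 25.0 | 7.1 | 0 |
| east | 40.0 | 10.9 | 0.6 |
| east | 50.0 | 13.4 | 0.8 |
| east | 60.0 | 16.0 | 1.1 |
| south-east | 2.00 | 0.2 | 0.4 |
| south-east | 4.00 | 0 | 0 |
| south-east | 6.00 | 0 | 0.8 |
| south-east | 8.00 | 0.6 | 0 |
| south-east | 10.0 | 0 | 0.2 |
| south-east | 12.0 | 0.4 | 0.3 |
| south-east | 15.0 | 1.2 | 0.7 |

(readings scatter by 0.5 percentage points)

- catalyst is single-handed; left-handed substrate and right-handed substrate are mirror images of each other, charged as a racemate, each of them at the stated concentration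
- solid reagent is a solid; its amount is given per volume of the solution
- the analysis behind the earlier runs scatters by 0.5 percentage points, standard deviation
- at the start none of the solid reagent is in solution

- the best flask by share of left-handed product in all that became left-handed product or right-handed product; "all alike" if 1.5 percentage points covers them all (winter / noon / spring / dusk / all alike)
- share of left-handed product in all that became left-handed product or right-handed product, winter
- share of left-handed product in all that became left-handed product or right-handed product, noon
- share of left-handed product in all that became left-handed product or right-handed product, spring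
- share of left-handed product in all that became left-handed product or right-handed product, dusk

At the start of the east run none of the solid reagent is in solution, and the reading at 4.00 min shows left-handed product at 0.6%, which the scatter cannot tell from nothing. From there the left-handed product of the east run climbs steadily, through the middle of the run, to a last reading of 16.0% at 60.0 min, while the right-handed product reads 1.1%.

I take each rate, at one temperature, as its own substrate times a factor common to both, holding catalyst and dissolved reagent. Dividing the two rates then removes that factor and time, and the integral says that the logarithm of the fraction of left-handed substrate remaining is a fixed multiple of the same logarithm for right-handed substrate. By its last readings the east run leaves 68.0% and 97.8% of the two charges, so the ratio of the two logarithms, the selectivity factor s, reads 17.3. It is a rough reading, with a scatter of 0.5 points standing against 1.1%.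

The south-east run gives no usable s, but its last left-handed reading, 1.97 mM at 15.0 min, lies between the east run's 1.00 mM at 12.0 min and 2.04 mM at 20.0 min. I therefore assume the same pace in mM for the asked flasks. At the end of spring that means about 3.46% left-handed product and 93.1% of the left-handed substrate remaining, so the two substrates still stand nearly equal and the share is close to s/(1+s). Taking s over to spring, which is warmer than the east run, I commit to 94.5% there. I expect the warm flasks lower, with winter between dusk and spring.

The forecast names spring as best, with 64% for winter, 74% for noon, 90% for spring and 60% for dusk, and it says “the coldest flask to be best”. On spring my number differs from its 90%.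

The flasks give 78.5% for winter, 86.3% for noon, 93.4% for spring and 76.1% for dusk, so spring is best, 1.1 points below my figure. Spring ends with 93% of its left-handed substrate still there, unbound. From spring to dusk the right-handed step speeds up by a factor of 11 and the left-handed by 2.4, which takes my s down to 3.87, a share of 79.5% against dusk's 76.1%.

    partner + catalyst + left-handed substrate → catalyst + left-handed product (k = 5700 /M²/s, Ea = 13.0 kJ/mol)
    partner + catalyst + right-handed substrate → catalyst + right-handed product (k = 390 /M²/s, Ea = 35.0 kJ/mol)
    solid reagent ⇌ partner, rate k3*(cs3 - [partner]) while solid is left; crystals form when [partner] > cs3 (solubility = 9.00 mM, k = 2.80 × 10⁻⁴ /s)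
    catalyst + added ligand ⇌ idle complex, settled at all times (K = 20000 /M, ΔH = −10.0 kJ/mol)
    catalyst ⇌ dormant form (K = 2.40, k = 0.00230 /s, Ea = 80.0 kJ/mol, ΔH = −1.00 kJ/mol)
    (constants at 0 °C)

The neighbour flask is winter read at 1.5 h. Applying s to its cold stretch, from the state at 20.0 min to left-handed substrate at 36.8%, gives right-handed product 1.53% and a share of 89.6%. The computed flask gives 1.66% and 88.8%.

(The readings were computed for an exercise, and the scatter is random.)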